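**Retrosynthetic overview**
1. 21 ⇒ enol ether 7 + o-quinone 20 (made in the flask from catechol 19): the 1,4-dioxane ring is closed last by an oxidative hetero-[4+2] of the two unprotected phenolic halves, the union thought to operate in the plant, run under a chiral phosphoric acid so that both stereocentres arise in that one step.
2. 7 ⇒ 3 + 5: ring B of the dienophile half is annulated onto an already oxidised, non-aromatic ring A (enolate arylation, aldol, aromatisation).
3. 19 ⇒ 17 ⇒ 16 ⇒ 14 + 11: ring B of the catechol half by amide-directed remote metalation of a biaryl; the O-methyl pattern is then reset (three OMe off, 9-OMe on).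
4. Ring order: ring B of 7 (step 4), ring B of 19 (step 10), dioxane ring (step 12).

Assumption: phenanthrene locants are used for both halves; 21 is the (3S,4S) cis-fused isomer of the given SMILES (C-3 = ketal carbon, C-4 = methine of the half derived from 7), and the TRIP enantiomer is chosen to deliver this sense (to be established on the first run).

**Route**

Step 1
Reactants: 1 2,2-dimethylcyclohexane-1,3-dione
Product: 2 4-hydroxy-2,2-dimethylcyclohex-4-ene-1,3-dione (enol form of the 1,3,4-trione)
Conditions: SeO2 (1.05 equiv), 1,4-dioxane/H2O 20:1, 90 °C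
Reagents that add atoms: selenium dioxide, O=[Se]=O
Why: Riley oxidation of the α-methylene next to a carbonyl of the symmetric, C-2-blocked dione gives the 1,2-dicarbonyl, which rests as the conjugated enol (diosphenol); no stereocentre.

Step 2
Reactants: 2 4-hydroxy-2,2-dimethylcyclohex-4-ene-1,3-dione
Product: 3 4-methoxy-2,2-dimethylcyclohex-4-ene-1,3-dione
Conditions: MeOH, TsOH·H2O (5 mol %), 3 Å MS, 50 °C
Reagents that add atoms: methanol, CO
Why: acid-catalysed enol etherification of a diosphenol (hemiketal at C-4, loss of water); C-2 is quaternary, so only this enol ether can form.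

Step 3
Reactants: 4 4-bromo-2-methoxy-1-methylbenzene (5-bromo-2-methylanisole)
Product: 5 1-(2-bromo-4-methoxy-5-methylphenyl)ethan-1-one
Conditions: AcCl (1.2 equiv), AlCl3 (1.3 equiv), CH2Cl2, 0 °C
Reagents that add atoms: acetyl chloride, CC(Cl)=O
Why: Friedel–Crafts acylation goes para to OMe (ortho to Br), since the only other OMe-activated position is crowded between OMe and Br.

Step 4
Reactants: 3 4-methoxy-2,2-dimethylcyclohex-4-ene-1,3-dione; 5 1-(2-bromo-4-methoxy-5-methylphenyl)ethan-1-one
Product: 7 9-hydroxy-3,6-dimethoxy-1,1,7-trimethylphenanthren-2(1H)-one, via arylated enedione 6 (not isolated)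
Conditions: Pd(OAc)2 (3 mol %), 2-di-tert-butylphosphino-2',4',6'-triisopropylbiphenyl (6 mol %), K3PO4 (2.2 equiv), 1,4-dioxane, 90 °C; aq. NH4Cl; crude 6 then TsOH·H2O (20 mol %), toluene, 4 Å MS, 90 °C
Reagents that add atoms: none
Why: Buchwald–Hartwig-type α-arylation of the vinylogous 1,3-dicarbonyl enolate of 3 at C-6 (3 is far more acidic than the aryl methyl ketone, so K3PO4 deprotonates only 3), then acid-catalysed intramolecular aldol condensation of the acetyl CH3 onto C-1 and tautomerisation to the naphthol; no stereocentre remains.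

Step 5
Reactants: 8 4-bromo-2,3-dimethylphenol
Product: 9 5-bromo-2-hydroxy-3,4-dimethylbenzaldehyde
Conditions: (CH2O)n (6 equiv), MgCl2 (1.5 equiv), Et3N (3.75 equiv), MeCN, reflux
Reagents that add atoms: paraformaldehyde (as formaldehyde), C=O
Why: Casnati–Skattebøl ortho-formylation (magnesium phenoxide hydroxymethylation, then Oppenauer-type oxidation by a second formaldehyde) at the only free ortho position.

Step 6
Reactants: 9 5-bromo-2-hydroxy-3,4-dimethylbenzaldehyde
Product: 10 5-bromo-3,4-dimethylbenzene-1,2-diol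
Conditions: 30% H2O2 (1.2 equiv), NaOH (1.1 equiv), H2O/THF, 0 °C to rt, N2; HCl work-up
Reagents that add atoms: hydrogen peroxide, OO
Why: Dakin oxidation of an o-hydroxybenzaldehyde (aryl migration in the peroxide adduct, formate hydrolysis) gives the catechol.

Step 7
Reactants: 10 5-bromo-3,4-dimethylbenzene-1,2-diol
Product: 11 1-bromo-4,5-dimethoxy-2,3-dimethylbenzene
Conditions: MeI (3 equiv), K2CO3 (3 equiv), acetone, reflux
Reagents that add atoms: iodomethane, CI
Why: double Williamson O-methylation; the methyl ethers survive the organolithium steps and all come off together in step 11.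

Step 8
Reactants: 12 4-methoxy-3-methylbenzoic acid
Product: 14 N,N-diethyl-4-methoxy-3-methylbenzamide, via acid chloride 13 (not isolated)
Conditions: SOCl2 (1.5 equiv), DMF (cat.), toluene, 70 °C; evaporate; then Et2NH (1.2 equiv), aq. NaOH, CH2Cl2, 0 °C
Reagents that add atoms: diethylamine, CCNCC
Why: acid chloride formation and Schotten–Baumann amidation; the diethylamide is the directing group for steps 9 and 10 and its carbonyl becomes C-9.

Step 9
Reactants: 14 N,N-diethyl-4-methoxy-3-methylbenzamide; 11 1-bromo-4,5-dimethoxy-2,3-dimethylbenzene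
Product: 16 N,N-diethyl-2-(4,5-dimethoxy-2,3-dimethylphenyl)-4-methoxy-5-methylbenzamide, via boronic acid 15 (not isolated)
Conditions: s-BuLi (1.1 equiv), TMEDA, THF, −78 °C; B(OMe)3, −78 °C to rt; then 11 (0.85 equiv), Pd(OAc)2 (3 mol %), 2-dicyclohexylphosphino-2',6'-dimethoxybiphenyl (6 mol %), aq. K3PO4, 70 °C
Reagents that add atoms: none
Why: directed ortho-metalation at the less hindered position ortho to CONEt2 (para to the ring methyl), borylation and one-pot Suzuki–Miyaura coupling give the di-ortho-substituted biaryl.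

Step 10
Reactants: 16 N,N-diethyl-2-(4,5-dimethoxy-2,3-dimethylphenyl)-4-methoxy-5-methylbenzamide
Product: 17 2,3,6-trimethoxy-1,7-dimethylphenanthren-9-ol
Conditions: LiN(iPr)2 (2.5 equiv), THF, 0 °C to rt; degassed aq. NH4Cl
Reagents that add atoms: none
Why: directed remote metalation (Snieckus): amide-complexed base deprotonates the 2'-methyl group, the benzylic anion attacks the amide carbonyl, and loss of LiNEt2 with tautomerisation gives the 9-phenanthrol (amide carbon = C-9, methyl carbon = C-10).

Step 11
Reactants: 17 2,3,6-trimethoxy-1,7-dimethylphenanthren-9-ol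
Product: 19 9-methoxy-1,7-dimethylphenanthrene-2,3,6-triol, via tetraol 18 (not isolated)
Conditions: BBr3 (5 equiv), CH2Cl2, −78 °C to rt; then MeOH (excess), 50 °C, argon; co-evaporate with MeOH
Reagents that add atoms: methanol, CO
Why: BBr3 cleaves the three aryl methyl ethers, and the HBr/MeOH formed on quenching etherifies only the 9-OH, the one phenol that reacts through its keto tautomer (9(10H)-phenanthrenone; acid-catalysed naphthol etherification).

Step 12
Reactants: 19 9-methoxy-1,7-dimethylphenanthrene-2,3,6-triol; 7 9-hydroxy-3,6-dimethoxy-1,1,7-trimethylphenanthren-2(1H)-one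
Product: 21 actephilol C, via o-quinone 20 (not isolated)
Conditions: 19, PhI(OAc)2 (1.0 equiv), CH2Cl2, −78 to −40 °C, 15 min; then added slowly to 7 (1.2 equiv), 3,3'-bis(2,4,6-triisopropylphenyl)-1,1'-binaphthyl-2,2'-diyl hydrogen phosphate (TRIP, 10 mol %, enantiomer as required for the (3S,4S) product), 4 Å MS, toluene, −60 to −30 °C
Reagents that add atoms: none
Why: Proposed new method: the catechol is oxidised to o-quinone 20, and the phosphoric acid hydrogen-bonds as donor to a quinone carbonyl (LUMO lowering) and as acceptor to the 9-OH of 7 (para to the styrenic carbon, HOMO raising), so the O=C–C=O heterodiene meets one face of the C3=C4 enol ether in an asynchronous inverse-electron-demand hetero-Diels–Alder reaction whose suprafacial C–O bond formation makes the dioxane cis-fused and sets C-3 and C-4 (S,S) together; the regiochemistry (C-4 to the unhindered oxygen on C-3 of 20, ketal carbon C-3 to the oxygen beside the C-1 methyl) is taken from the natural product and is a stated risk; the closest known reaction types are the uncatalysed [4+2] of o-quinones with styrenes and enol ethers to 1,4-benzodioxanes and chiral phosphoric acid-catalysed annulations of hydroxystyrenes with quinone-type electrophiles.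

**Compound list**
1 | 2,2-dimethylcyclohexane-1,3-dione | CC1(C)C(=O)CCCC1=O | starting material
2 | 4-hydroxy-2,2-dimethylcyclohex-4-ene-1,3-dione | OC1=CCC(=O)C(C)(C)C1=O | intermediate
3 | 4-methoxy-2,2-dimethylcyclohex-4-ene-1,3-dione | COC1=CCC(=O)C(C)(C)C1=O | intermediate
4 | 4-bromo-2-methoxy-1-methylbenzene | COc1cc(Br)ccc1C | starting material
5 | 1-(2-bromo-4-methoxy-5-methylphenyl)ethan-1-one | CC(=O)c1cc(C)c(OC)cc1Br | intermediate
6 | 6-(2-acetyl-5-methoxy-4-methylphenyl)-4-methoxy-2,2-dimethylcyclohex-4-ene-1,3-dione | COC1=CC(c2cc(OC)c(C)cc2C(C)=O)C(=O)C(C)(C)C1=O | intermediate (not isolated)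
7 | 9-hydroxy-3,6-dimethoxy-1,1,7-trimethylphenanthren-2(1H)-one | COC1=Cc2c(cc(O)c3cc(C)c(OC)cc23)C(C)(C)C1=O | intermediate
8 | 4-bromo-2,3-dimethylphenol | Cc1c(C)c(Br)ccc1O | starting material
9 | 5-bromo-2-hydroxy-3,4-dimethylbenzaldehyde | O=Cc1cc(Br)c(C)c(C)c1O | intermediate
10 | 5-bromo-3,4-dimethylbenzene-1,2-diol | Oc1cc(Br)c(C)c(C)c1O | intermediate
11 | 1-bromo-4,5-dimethoxy-2,3-dimethylbenzene | COc1cc(Br)c(C)c(C)c1OC | intermediate
12 | 4-methoxy-3-methylbenzoic acid | COc1ccc(C(=O)O)cc1C | starting material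
13 | 4-methoxy-3-methylbenzoyl chloride | COc1ccc(C(=O)Cl)cc1C | intermediate (not isolated)
14 | N,N-diethyl-4-methoxy-3-methylbenzamide | CCN(CC)C(=O)c1ccc(OC)c(C)c1 | intermediate
15 | [2-(diethylcarbamoyl)-5-methoxy-4-methylphenyl]boronic acid | CCN(CC)C(=O)c1cc(C)c(OC)cc1B(O)O | intermediate (not isolated)
16 | N,N-diethyl-2-(4,5-dimethoxy-2,3-dimethylphenyl)-4-methoxy-5-methylbenzamide | CCN(CC)C(=O)c1cc(C)c(OC)cc1-c1cc(OC)c(OC)c(C)c1C | intermediate
17 | 2,3,6-trimethoxy-1,7-dimethylphenanthren-9-ol | COc1c(OC)cc2c(cc(O)c3cc(C)c(OC)cc32)c1C | intermediate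
18 | 1,7-dimethylphenanthrene-2,3,6,9-tetraol | Oc1c(O)cc2c(cc(O)c3cc(C)c(O)cc32)c1C | intermediate (not isolated)
19 | 9-methoxy-1,7-dimethylphenanthrene-2,3,6-triol | Oc1c(O)cc2c(cc(OC)c3cc(C)c(O)cc32)c1C | intermediate
20 | 6-hydroxy-9-methoxy-1,7-dimethylphenanthrene-2,3-dione | O=C1C(=O)C=C2c3cc(O)c(C)cc3C(OC)=CC2=C1C | intermediate (not isolated)
21 | actephilol C: (3S,4S) cis-fused 1,4-benzodioxane; ketal carbon C-3 of the half from 7 carries OMe and the oxygen on C-2 of the half from 19, methine C-4 carries the oxygen on C-3 of that half | COc1cc2c3c(cc(O)c2cc1C)C(C)(C)C(=O)[C@@]1(OC)Oc2c(cc4c(cc(OC)c5cc(C)c(O)cc54)c2C)O[C@@H]31 | target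

**Totals**
Total steps: 12. Longest linear sequence: 7 steps (8 → 9 → 10 → 11 → 16 → 17 → 19 → 21).

**Steps most likely to fail, with fallbacks**

Step 12 (regiochemistry of the cycloaddition, competing oxidation of the free naphthol of 7 and the level of enantiocontrol are all untested). The fallback sets out from 7 and 19 and gives up catalyst control. The two are stirred with Ag2O (2.2 equiv) in benzene–acetone at rt, the classical biomimetic oxidative coupling for benzodioxane neolignans, passing through 20. This gives the racemic cis-adduct, that is 21 together with ent-actephilol C F1. The enantiomers are separated by preparative HPLC on an amylose tris(3,5-dimethylphenylcarbamate) phase, with the configuration checked by ECD, and the route is rejoined at 21.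

Step 4 (the stabilised enolate of 3 may arylate poorly with the ortho-acyl bromide, and the free methyl ketone may self-condense). The fallback sets out from 3 and 5 and splits the cascade into a protected, stepwise sequence in which no methyl ketone is present during the C–C coupling. Compound 5 is converted with ethylene glycol and TsOH (toluene, Dean–Stark) into 2-(2-bromo-4-methoxy-5-methylphenyl)-2-methyl-1,3-dioxolane F2. Pd(OAc)2/phosphine/K3PO4 arylation of 3 with it gives 6-[5-methoxy-4-methyl-2-(2-methyl-1,3-dioxolan-2-yl)phenyl]-4-methoxy-2,2-dimethylcyclohex-4-ene-1,3-dione F3, which is isolated. Aqueous HCl/THF then releases 6, which is closed and aromatised with TsOH in toluene, and the route is rejoined at 7.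

Step 11 (the air-sensitive tetraol 18 and the selectivity of the in-flask 9-O-methylation). The fallback sets out from 16 and installs the 9-O-methyl group by alkylation instead. BBr3 on the biaryl gives N,N-diethyl-2-(4,5-dihydroxy-2,3-dimethylphenyl)-4-hydroxy-5-methylbenzamide F4. MOMCl/iPr2NEt gives N,N-diethyl-2-[4,5-bis(methoxymethoxy)-2,3-dimethylphenyl]-4-(methoxymethoxy)-5-methylbenzamide F5. LiN(iPr)2 closes ring B to 2,3,6-tris(methoxymethoxy)-1,7-dimethylphenanthren-9-ol F6. MeI/K2CO3 gives 9-methoxy-2,3,6-tris(methoxymethoxy)-1,7-dimethylphenanthrene F7. HCl in MeOH removes the three MOM groups and the route is rejoined at 19.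

**Further compounds**
F1 | step 12 | ent-actephilol C (3R,4R) | COc1cc2c3c(cc(O)c2cc1C)C(C)(C)C(=O)[C@]1(OC)Oc2c(cc4c(cc(OC)c5cc(C)c(O)cc54)c2C)O[C@H]31
F2 | step 4 | 2-(2-bromo-4-methoxy-5-methylphenyl)-2-methyl-1,3-dioxolane | COc1cc(Br)c(cc1C)C2(C)OCCO2
F3 | step 4 | 6-[5-methoxy-4-methyl-2-(2-methyl-1,3-dioxolan-2-yl)phenyl]-4-methoxy-2,2-dimethylcyclohex-4-ene-1,3-dione | COC1=CC(c2cc(OC)c(C)cc2C3(C)OCCO3)C(=O)C(C)(C)C1=O
F4 | step 11 | N,N-diethyl-2-(4,5-dihydroxy-2,3-dimethylphenyl)-4-hydroxy-5-methylbenzamide | CCN(CC)C(=O)c1cc(C)c(O)cc1-c1cc(O)c(O)c(C)c1C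
F5 | step 11 | N,N-diethyl-2-[4,5-bis(methoxymethoxy)-2,3-dimethylphenyl]-4-(methoxymethoxy)-5-methylbenzamide | CCN(CC)C(=O)c1cc(C)c(OCOC)cc1-c1cc(OCOC)c(OCOC)c(C)c1C
F6 | step 11 | 2,3,6-tris(methoxymethoxy)-1,7-dimethylphenanthren-9-ol | COCOc1c(OCOC)cc2c(cc(O)c3cc(C)c(OCOC)cc32)c1C
F7 | step 11 | 9-methoxy-2,3,6-tris(methoxymethoxy)-1,7-dimethylphenanthrene | COCOc1c(OCOC)cc2c(cc(OC)c3cc(C)c(OCOC)cc32)c1C
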